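**Assumption:** 4-(benzyloxy)-3-methoxybenzyl chloride and 4-(benzyloxy)-3-methoxybenzaldehyde are bought (both are vanillin-derived). The target is the trans-1,2 isomer, (1S,2R) as drawn.

## Retrosynthetic overview
- The target is the dihydronaphthalene diol. Its C2 and C3 CH2OH groups come from a diester (DIBAL), and its two phenols from benzyl ethers.
- The only ring (C1–C8a bond, C1 stereocentre) is closed by an electrochemical benzylic C–H / arene C–H Friedel–Crafts cyclisation of an (E)-arylidene 2-benzylsuccinate. The ring B benzylic position is oxidised selectively because the acrylate-conjugated ring A' is much harder to oxidise, and the C2 stereocentre sets C1 trans.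
- The arylidene comes from aldol/dehydration of a chiral 2-benzylsuccinate.
- The C2 stereocentre comes from anti-selective alkylation of dimethyl L-malate. The malate carbinol carbon then becomes the alkene carbon C3, so its stereocentre is removed.

## Route

**Step 1**
Reactants: 1 (dimethyl (S)-malate) + 2 (4-(benzyloxy)-3-methoxybenzyl chloride)
Product: 3 (dimethyl (2S,3R)-2-hydroxy-3-[4-(benzyloxy)-3-methoxybenzyl]succinate)
Conditions: LDA (2.3 equiv), THF, –78 → –20 °C; then 2, NaI (cat.), –20 °C → rt
Reagents that add atoms: 2, COc1cc(CCl)ccc1OCc1ccccc1 (adds the ArCH2 group)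
Why: Seebach dianion alkylation of malate. The chelated alkoxide/enolate is alkylated anti to the carbinol centre, which sets the future C2 centre (R) from the malate (S) centre.

**Step 2**
Reactants: 3 + 4 (phenyl chlorothionoformate)
Product: 5 (O-phenyl thiocarbonate of 3, same stereochemistry)
Conditions: 4 (1.5 equiv), pyridine, DMAP (cat.), CH2Cl2, 0 °C → rt
Reagents that add atoms: phenyl chlorothionoformate, S=C(Cl)Oc1ccccc1 (adds PhOC(=S))
Why: O-Acylation of the secondary alcohol (Barton–McCombie precursor). No stereocentre is touched.

**Step 3**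
Reactants: 5
Product: 6 (dimethyl (R)-2-[4-(benzyloxy)-3-methoxybenzyl]succinate)
Conditions: Bu3SnH (2 equiv), AIBN (cat.), toluene, 90 °C
Reagents that add atoms: none
Why: Barton–McCombie deoxygenation removes the temporary carbinol centre and leaves the benzyl-bearing stereocentre untouched, because the radical sits on the neighbouring CH2.

**Step 4**
Reactants: 6 + 7 (4-(benzyloxy)-3-methoxybenzaldehyde)
Product: 8 (dimethyl 2-[aryl(hydroxy)methyl]-3-(arylmethyl)succinate; C3 (R) retained, carbinol/α-centres as a diastereomer mixture)
Conditions: LDA (1.05 equiv), THF, –78 °C; then 7, –78 °C; NH4Cl quench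
Reagents that add atoms: 7, COc1cc(C=O)ccc1OCc1ccccc1 (adds ArCH(OH))
Why: Aldol addition of the kinetic ester enolate at the less hindered CH2. The two new centres are destroyed in the next step.

**Step 5**
Reactants: 8
Product: 9 (dimethyl (E)-2-(4-benzyloxy-3-methoxybenzylidene)-3-[(4-benzyloxy-3-methoxyphenyl)methyl]succinate, C3 (R))
Conditions: MsCl, Et3N, CH2Cl2, 0 °C → rt
Reagents that add atoms: none (the mesylate is lost)
Why: Mesylation then E1cB elimination. Under mild amine base the thermodynamic (E)-alkene forms, with Ar' trans to the ester and cis to the stereocentre, which is the geometry needed for ring closure. The Z isomer is removed by chromatography.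

**Step 6**
Reactants: 9
Product: 10 (dimethyl (1S,2R)-6,7-… i.e. 1-[4-(benzyloxy)-3-methoxyphenyl]-7-(benzyloxy)-6-methoxy-1,2-dihydronaphthalene-2,3-dicarboxylate)
Conditions: constant-current electrolysis (5 mA, ~2.2 F/mol), undivided cell, graphite anode, Pt cathode, nBu4NPF6 (0.05 M), HFIP/CH2Cl2 (1:3), 25 °C
Reagents that add atoms: none (H2 evolves at the cathode)
Why: Proposed new method: intramolecular anodic dehydrogenative benzylic C(sp3)–H / arene C(sp2)–H coupling.
- Ring B is oxidised at the anode to its radical cation, because the acrylate-conjugated ring A' is harder to oxidise.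
- Loss of the benzylic proton and a second oxidation give the p-alkoxy-stabilised benzylic cation at C7.
- The tethered ring A' attacks through its carbon para to OMe (6-membered transition state). The C8 ester sits pseudo-equatorial, so the new C1 centre is trans to C2, giving (1S,2R).
- Closest known chemistry: DDQ or anodic benzylic C–H functionalisation, and the quinone-methide/arene closure that gives 8–8' cyclic ferulate dimers.
- HFIP stabilises the cation and no base is added, which disfavours elimination.

**Step 7**
Reactants: 10
Product: 11 (dimethyl (1S,2R)-7-hydroxy-1-(4-hydroxy-3-methoxyphenyl)-6-methoxy-1,2-dihydronaphthalene-2,3-dicarboxylate)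
Conditions: BCl3 (6 equiv), pentamethylbenzene (6 equiv), CH2Cl2, –78 °C
Reagents that add atoms: none
Why: Cation-scavenged aryl benzyl ether cleavage. It avoids hydrogenolysis, which would reduce the conjugated alkene, and leaves the esters and stereocentres intact.

**Step 8**
Reactants: 11
Product: 12 (target, (1S,2R) diol)
Conditions: DIBAL-H (10 equiv), CH2Cl2, –78 → 0 °C; Rochelle salt work-up
Reagents that add atoms: none
Why: DIBAL reduces the saturated ester and gives 1,2-reduction of the α,β-unsaturated ester, so the C3=C4 alkene survives. The phenols are carried as aluminium phenoxides, and the non-basic conditions avoid epimerising C2.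

## Compound list
1 | dimethyl (S)-malate | COC(=O)C[C@H](O)C(=O)OC | starting material
2 | 4-(benzyloxy)-3-methoxybenzyl chloride | COc1cc(CCl)ccc1OCc1ccccc1 | starting material
3 | dimethyl (2S,3R)-2-hydroxy-3-[4-(benzyloxy)-3-methoxybenzyl]succinate | COC(=O)[C@@H](O)[C@@H](Cc1ccc(OCc2ccccc2)c(OC)c1)C(=O)OC | intermediate
4 | phenyl chlorothionoformate | S=C(Cl)Oc1ccccc1 | starting material
5 | O-phenyl thiocarbonate of 3 | COC(=O)[C@@H](OC(=S)Oc1ccccc1)[C@@H](Cc1ccc(OCc2ccccc2)c(OC)c1)C(=O)OC | intermediate
6 | dimethyl (R)-2-[4-(benzyloxy)-3-methoxybenzyl]succinate | COC(=O)C[C@@H](Cc1ccc(OCc2ccccc2)c(OC)c1)C(=O)OC | intermediate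
7 | 4-(benzyloxy)-3-methoxybenzaldehyde | COc1cc(C=O)ccc1OCc1ccccc1 | starting material
8 | aldol adduct (C3 (R); other centres mixed) | COC(=O)C(C(O)c1ccc(OCc2ccccc2)c(OC)c1)[C@@H](Cc1ccc(OCc2ccccc2)c(OC)c1)C(=O)OC | intermediate
9 | (E)-arylidene diester | COC(=O)/C(=C/c1ccc(OCc2ccccc2)c(OC)c1)[C@@H](Cc1ccc(OCc2ccccc2)c(OC)c1)C(=O)OC | intermediate
10 | cyclised bis(benzyl ether) diester, (1S,2R) | COc1cc([C@H]2c3cc(OCc4ccccc4)c(OC)cc3C=C(C(=O)OC)[C@@H]2C(=O)OC)ccc1OCc1ccccc1 | intermediate
11 | diphenol diester, (1S,2R) | COc1cc([C@H]2c3cc(O)c(OC)cc3C=C(C(=O)OC)[C@@H]2C(=O)OC)ccc1O | intermediate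
12 | target (1S,2R) | COc1cc([C@H]2c3cc(O)c(OC)cc3C=C(CO)[C@@H]2CO)ccc1O | target

**Total steps:** 8. **Longest linear sequence:** 8.

## Three steps most likely to fail
1. **Step 6 (proposed new electrochemical cyclisation).**
   - Risks: over-oxidation of the product to the arylnaphthalene, lactonisation onto the C9' ester, and a modest trans:cis ratio.
   - Fallback (known chemistry): DDQ/H2O benzylic hydroxylation of 9 at C7, then BF3·OEt2 Friedel–Crafts hydroxyalkylation (the classical conidendrin-type closure). The cation again sets C1 trans to C2.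
2. **Step 4 (aldol regiochemistry and C3 integrity).** Enolisation at the tertiary α-carbon would scramble C3.
   - Fallback: convert 6 to the β-(arylmethyl)-γ-butyrolactone (anhydride, regioselective NaBH4 reduction), where only one α-CH2 is enolisable. Run aldol/dehydration there, carry the lactone through the electrochemical closure, and reduce with DIBAL in place of step 8.
3. **Step 8 (DIBAL reduction of the conjugated diester with free phenols).** Conjugate reduction or C2 epimerisation is possible.
   - Fallback: non-epimerising ester cleavage (Me3SnOH) to the diacid, then BH3·THF reduction.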